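The 3,4-cis-disubstituted tetrahydrofuran is disconnected by treating one carbonyl carbon as a temporary tie between C7 (carbinol carbon) and C7' (benzylic CH2), which sit on the same face of the ring on C8 and C8'. An enantioselective Pauson–Khand reaction of an allyl arylpropargyl ether with CO then makes C8–C8', both bonds to the bridging carbonyl, the oxacycle and a fused cyclopentenone in one operation, setting C8'. Convex-face hydrogenation sets C8 and C7. Baeyer–Villiger migration of C7 installs its oxygen with retention, and the carbonyl carbon finally leaves as CO2 in a decarboxylative arylation that attaches the second arene. The precursor is the triisopropylsilyl-protected aryl enyne 4.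

Key step: step 3

Remarks and assumptions
- Lignan numbering is used: C7 = carbinol carbon, C8 = ring carbon bearing it, C7' = benzylic CH2, C8' = ring carbon bearing it, C9 and C9' = the two OCH2 carbons. The target is (7S,8S,8'R), with C7 and C7' cis on the ring.
- Assumption: (R)-BINAP is taken as the ligand antipode that delivers the 5R enone 6. The sense of induction is to be checked on the first batch, and (S)-BINAP is used instead if it proves opposite.
- The phenols are carried as triisopropylsilyl ethers, because a tert-butyldimethylsilyl aryl ether would not be expected to survive the hydroxide opening of the lactone in step 6. One silylated bromide 2 serves both arenes, and all three silyl groups fall in the final fluoride step.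

Step 1
Reactants: 1 5-bromo-2-methoxyphenol
Product: 2 (5-bromo-2-methoxyphenoxy)triisopropylsilane
Conditions: TIPSCl, imidazole, DMF, 25 °C
Reagents that add atoms: triisopropylsilyl chloride (TIPSCl), CC(C)[Si](Cl)(C(C)C)C(C)C
Why: Imidazole-promoted O-silylation of a phenol is routine, and the bulky triisopropylsilyl aryl ether is chosen for its resistance to the amine, hydroxide and organometallic conditions that follow.

Step 2
Reactants: 2 (5-bromo-2-methoxyphenoxy)triisopropylsilane; 3 3-(allyloxy)prop-1-yne
Product: 4 allyl 3-[4-methoxy-3-(triisopropylsilyloxy)phenyl]prop-2-yn-1-yl ether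
Conditions: Pd(PhCN)2Cl2 (3 mol %), P(t-Bu)3 (6 mol %), CuI (2 mol %), i-Pr2NH, 1,4-dioxane, 25 °C
Reagents that add atoms: none
Why: Sonogashira coupling with a bulky electron-rich phosphine should let the electron-rich aryl bromide react at room temperature, which avoids base-induced isomerisation of the propargyl ether and leaves the allyl group untouched.

Step 3
Reactants: 4 allyl 3-[4-methoxy-3-(triisopropylsilyloxy)phenyl]prop-2-yn-1-yl ether; 5 carbon monoxide
Product: 6 (5R)-2-[4-methoxy-3-(triisopropylsilyloxy)phenyl]-7-oxabicyclo[3.3.0]oct-1-en-3-one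
Conditions: [Rh(CO)2Cl]2 (3 mol %), (R)-BINAP (9 mol %), AgOTf (12 mol %), CO (1 atm), THF, 90 °C (sealed vessel)
Reagents that add atoms: none
Why: A cationic monovalent rhodium–BINAP complex (chloride removed by AgOTf) binds the alkyne and alkene of 4 and undergoes oxidative cyclisation to a rhodacyclopentene of trivalent rhodium, which forms C8–C8'; CO then inserts into a Rh–C bond and C–C reductive elimination releases the enone, forming C7–C(O) and C(O)–C7' and returning monovalent rhodium. The closest known reaction type is the catalytic enantioselective intramolecular Pauson–Khand (2+2+1) cyclocarbonylation of 1,6-enynes, for which allyl arylpropargyl ethers are standard substrates. The oxacycle closes during the oxidative cyclisation in a 5-exo sense with respect to both the alkyne and the alkene, and the cyclopentenone closes by carbonyl insertion followed by reductive elimination from a six-membered acyl rhodacycle. The only new stereocentre, C8' (bicyclic C5), is set under catalyst control, the C2-symmetric diphosphine deciding which alkene enantioface enters the oxidative cyclisation. The step needs this enantioface selectivity and the regiochemistry that places CO between the aryl-bearing alkyne carbon and the terminal alkene carbon; the three-atom ether tether fixes the regiochemistry, and the internal aryl alkyne with a monosubstituted alkene disfavours alkyne oligomerisation and gives a tetrasubstituted enone that cannot isomerise.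

Step 4
Reactants: 6 (5R)-2-[4-methoxy-3-(triisopropylsilyloxy)phenyl]-7-oxabicyclo[3.3.0]oct-1-en-3-one
Product: 7 (1R,2S,5R)-2-[4-methoxy-3-(triisopropylsilyloxy)phenyl]-7-oxabicyclo[3.3.0]octan-3-one
Conditions: H2 (1 atm), 10% Pd/C, EtOAc, 25 °C
Reagents that add atoms: none
Why: Heterogeneous catalytic hydrogenation adds both hydrogens syn to C7=C8 from the face of H8' (the only face that leads to a cis-fused bicycle), which sets C8 (cis ring fusion) and C7 (aryl endo, H7 cis to H8 and H8'); the neutral medium and direct use of crude 7 limit enolisation of the α-aryl ketone.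

Step 5
Reactants: 7 (1R,2S,5R)-2-[4-methoxy-3-(triisopropylsilyloxy)phenyl]-7-oxabicyclo[3.3.0]octan-3-one
Product: 8 (3aS,4S,7aR)-4-[4-methoxy-3-(triisopropylsilyloxy)phenyl]tetrahydro-1H-furo[3,4-c]pyran-6(4H)-one
Conditions: mCPBA, NaHCO3, CH2Cl2, 0 → 25 °C
Reagents that add atoms: 3-chloroperoxybenzoic acid (mCPBA), OOC(=O)c1cccc(Cl)c1
Why: In this Baeyer–Villiger oxidation the secondary, electron-rich benzylic C7 should migrate in preference to the C7' methylene and does so with retention, so the C7–O bond of the target is installed with the 7S configuration, while the bicarbonate buffer suppresses acid-promoted epimerisation of the ketone and ionisation of the benzylic lactone.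

Step 6
Reactants: 8 (3aS,4S,7aR)-4-[4-methoxy-3-(triisopropylsilyloxy)phenyl]tetrahydro-1H-furo[3,4-c]pyran-6(4H)-one
Product: 11 2-[(3R,4S)-4-{(S)-(tert-butyldimethylsilyloxy)[4-methoxy-3-(triisopropylsilyloxy)phenyl]methyl}tetrahydrofuran-3-yl]acetic acid, via lithium hydroxy-carboxylate 9 (not isolated), via silyl ether silyl ester 10 (not isolated)
Conditions: LiOH·H2O, THF–H2O, 0 °C; evaporate; TBSCl, imidazole, DMF, 25 °C; K2CO3, MeOH–THF–H2O, 0 °C; pH 5 work-up
Reagents that add atoms: lithium hydroxide, [Li+].[OH-]; tert-butyldimethylsilyl chloride (TBSCl), CC(C)(C)[Si](C)(C)Cl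
Why: Saponification cleaves the acyl–oxygen bond and leaves C7 untouched, exhaustive silylation of the salt blocks relactonisation, and the far more labile silyl ester is then hydrolysed selectively by mild carbonate, conditions the hindered aryl triisopropylsilyl ether and the secondary silyl ether should tolerate.

Step 7
Reactants: 11 2-[(3R,4S)-4-{(S)-(tert-butyldimethylsilyloxy)[4-methoxy-3-(triisopropylsilyloxy)phenyl]methyl}tetrahydrofuran-3-yl]acetic acid
Product: 12 1,3-dioxoisoindolin-2-yl 2-[(3R,4S)-4-{(S)-(tert-butyldimethylsilyloxy)[4-methoxy-3-(triisopropylsilyloxy)phenyl]methyl}tetrahydrofuran-3-yl]acetate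
Conditions: N-hydroxyphthalimide, DIC, DMAP (cat.), CH2Cl2, 25 °C
Reagents that add atoms: N-hydroxyphthalimide, ON1C(=O)c2ccccc2C1=O
Why: Carbodiimide-mediated (Steglich-type) esterification of an unhindered primary acetic acid with N-hydroxyphthalimide is standard for making redox-active esters, and the silylated C7 oxygen cannot intercept the activated acyl group.

Step 8
Reactants: 2 (5-bromo-2-methoxyphenoxy)triisopropylsilane
Product: 14 [4-methoxy-3-(triisopropylsilyloxy)phenyl]zinc chloride, via arylmagnesium bromide 13 (not isolated)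
Conditions: Mg, LiCl, THF, 25 °C; then ZnCl2, THF, 0 → 25 °C
Reagents that add atoms: zinc chloride, Cl[Zn]Cl
Why: LiCl-assisted magnesium insertion (Grignard formation) followed by transmetalation to zinc should give a titratable arylzinc chloride solution that is used directly, the silyl ether being inert and meta to the metal so that no silyl migration is possible.

Step 9
Reactants: 12 1,3-dioxoisoindolin-2-yl 2-[(3R,4S)-4-{(S)-(tert-butyldimethylsilyloxy)[4-methoxy-3-(triisopropylsilyloxy)phenyl]methyl}tetrahydrofuran-3-yl]acetate; 14 [4-methoxy-3-(triisopropylsilyloxy)phenyl]zinc chloride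
Product: 15 (3R,4S)-3-[4-methoxy-3-(triisopropylsilyloxy)benzyl]-4-{(S)-(tert-butyldimethylsilyloxy)[4-methoxy-3-(triisopropylsilyloxy)phenyl]methyl}tetrahydrofuran
Conditions: NiCl2(dme) (20 mol %), 4,4'-di-tert-butyl-2,2'-bipyridine (40 mol %), 14 (3 equiv), THF–DMF, 25 °C
Reagents that add atoms: none
Why: In this nickel-catalysed decarboxylative Negishi-type arylation of a redox-active ester, single-electron reduction of 12 by an arylnickel species expels phthalimide and CO2, and the primary C7' radical is captured at nickel and coupled with the aryl group by reductive elimination, a process established for primary alkyl esters that removes the bridging carbon and leaves all three stereocentres untouched.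

Step 10
Reactants: 15 (3R,4S)-3-[4-methoxy-3-(triisopropylsilyloxy)benzyl]-4-{(S)-(tert-butyldimethylsilyloxy)[4-methoxy-3-(triisopropylsilyloxy)phenyl]methyl}tetrahydrofuran
Product: 16 (S)-(3-hydroxy-4-methoxyphenyl)[(3S,4R)-4-(3-hydroxy-4-methoxybenzyl)tetrahydrofuran-3-yl]methanol
Conditions: TBAF, AcOH, THF, 0 → 25 °C
Reagents that add atoms: none
Why: Fluoride-driven desilylation should cleave both aryl silyl ethers and the benzylic silyl ether in one operation, and the acetic acid buffer keeps the medium close to neutral so that the electron-rich benzylic alcohol is neither ionised nor epimerised.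

Compound list
1 | 5-bromo-2-methoxyphenol | COc1ccc(Br)cc1O | starting material
2 | (5-bromo-2-methoxyphenoxy)triisopropylsilane | COc1ccc(Br)cc1O[Si](C(C)C)(C(C)C)C(C)C | intermediate
3 | 3-(allyloxy)prop-1-yne | C=CCOCC#C | starting material
4 | allyl 3-[4-methoxy-3-(triisopropylsilyloxy)phenyl]prop-2-yn-1-yl ether | C=CCOCC#Cc1ccc(OC)c(O[Si](C(C)C)(C(C)C)C(C)C)c1 | intermediate
5 | carbon monoxide | [C-]#[O+] | starting material
6 | (5R)-2-[4-methoxy-3-(triisopropylsilyloxy)phenyl]-7-oxabicyclo[3.3.0]oct-1-en-3-one | O=C1C[C@H]2COCC2=C1c1ccc(OC)c(O[Si](C(C)C)(C(C)C)C(C)C)c1 | intermediate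
7 | (1R,2S,5R)-2-[4-methoxy-3-(triisopropylsilyloxy)phenyl]-7-oxabicyclo[3.3.0]octan-3-one (cis-fused, H1, H2 and H5 on one face, aryl endo) | O=C1C[C@H]2COC[C@H]2[C@H]1c3ccc(OC)c(O[Si](C(C)C)(C(C)C)C(C)C)c3 | intermediate
8 | (3aS,4S,7aR)-4-[4-methoxy-3-(triisopropylsilyloxy)phenyl]tetrahydro-1H-furo[3,4-c]pyran-6(4H)-one (cis-fused δ-lactone, 7S,8S,8'R) | O=C1C[C@H]2COC[C@H]2[C@H](O1)c3ccc(OC)c(O[Si](C(C)C)(C(C)C)C(C)C)c3 | intermediate
9 | lithium 2-[(3R,4S)-4-{(S)-hydroxy[4-methoxy-3-(triisopropylsilyloxy)phenyl]methyl}tetrahydrofuran-3-yl]acetate | [Li+].[O-]C(=O)C[C@H]1COC[C@H]1[C@H](O)c3ccc(OC)c(O[Si](C(C)C)(C(C)C)C(C)C)c3 | intermediate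
10 | tert-butyldimethylsilyl 2-[(3R,4S)-4-{(S)-(tert-butyldimethylsilyloxy)[4-methoxy-3-(triisopropylsilyloxy)phenyl]methyl}tetrahydrofuran-3-yl]acetate | CC(C)(C)[Si](C)(C)OC(=O)C[C@H]1COC[C@H]1[C@H](O[Si](C)(C)C(C)(C)C)c3ccc(OC)c(O[Si](C(C)C)(C(C)C)C(C)C)c3 | intermediate
11 | 2-[(3R,4S)-4-{(S)-(tert-butyldimethylsilyloxy)[4-methoxy-3-(triisopropylsilyloxy)phenyl]methyl}tetrahydrofuran-3-yl]acetic acid | OC(=O)C[C@H]1COC[C@H]1[C@H](O[Si](C)(C)C(C)(C)C)c3ccc(OC)c(O[Si](C(C)C)(C(C)C)C(C)C)c3 | intermediate
12 | 1,3-dioxoisoindolin-2-yl 2-[(3R,4S)-4-{(S)-(tert-butyldimethylsilyloxy)[4-methoxy-3-(triisopropylsilyloxy)phenyl]methyl}tetrahydrofuran-3-yl]acetate | O=C(C[C@H]1COC[C@H]1[C@H](O[Si](C)(C)C(C)(C)C)c3ccc(OC)c(O[Si](C(C)C)(C(C)C)C(C)C)c3)ON4C(=O)c5ccccc5C4=O | intermediate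
13 | [4-methoxy-3-(triisopropylsilyloxy)phenyl]magnesium bromide | COc1ccc([Mg]Br)cc1O[Si](C(C)C)(C(C)C)C(C)C | intermediate
14 | [4-methoxy-3-(triisopropylsilyloxy)phenyl]zinc chloride | COc1ccc([Zn]Cl)cc1O[Si](C(C)C)(C(C)C)C(C)C | intermediate
15 | (3R,4S)-3-[4-methoxy-3-(triisopropylsilyloxy)benzyl]-4-{(S)-(tert-butyldimethylsilyloxy)[4-methoxy-3-(triisopropylsilyloxy)phenyl]methyl}tetrahydrofuran | COc1ccc(C[C@H]2COC[C@H]2[C@H](O[Si](C)(C)C(C)(C)C)c3ccc(OC)c(O[Si](C(C)C)(C(C)C)C(C)C)c3)cc1O[Si](C(C)C)(C(C)C)C(C)C | intermediate
16 | (S)-(3-hydroxy-4-methoxyphenyl)[(3S,4R)-4-(3-hydroxy-4-methoxybenzyl)tetrahydrofuran-3-yl]methanol | COc1ccc(C[C@H]2COC[C@H]2[C@H](O)c2ccc(OC)c(O)c2)cc1O | target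

Total step count: 10
Longest linear sequence: 9 steps (steps 1–7, 9 and 10; step 8 is a one-step side branch from 2)

Steps most likely to fail

Step 3. Enantioface discrimination may be insufficient at the temperature needed for turnover, and the enyne may be diverted into cycloisomerisation when the metal is starved of CO. Fallback: setting out from 4, a racemic Pauson–Khand reaction with catalytic Co2(CO)8 and tetramethylthiourea under CO (1 atm) in toluene at 70 °C would give the racemic enone F1. Its enantiomers would be separated by preparative supercritical-fluid chromatography on a chiral stationary phase, and the 5R antipode rejoins the route as 6.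

Step 9. The redox-active ester may be reduced and lost as the decarboxylated alkane or dimer before the alkyl radical is intercepted, and transmetalation from the electron-rich arylzinc may be slow. Fallback: setting out from 12, copper-catalysed decarboxylative borylation (Cu(acac)2, B2pin2, LiOH·H2O, MgCl2, dioxane–DMF, 25 °C) would give the primary pinacol boronate F2. A Suzuki–Miyaura alkyl–aryl coupling of F2 with bromide 2 (Pd(OAc)2, RuPhos, K3PO4, toluene–H2O, 80 °C) then returns to the route at 15. Any aryl silyl ether lost to the aqueous base is harmless, because step 10 removes all silyl groups.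

Step 5. Enolisation of the α-aryl ketone under the peracid conditions may move the aryl group to the exo face before oxygen insertion, which would carry the wrong C7 configuration into the lactone. Fallback: setting out from 7, the ketone is deliberately equilibrated (DBU, CH2Cl2, 25 °C) to the thermodynamically preferred exo-aryl ketone F3. Baeyer–Villiger oxidation with retention (mCPBA, NaHCO3) would give the 7-epi lactone F4, and hydroxide opening with careful acidification at 0 °C would give the 7-epi hydroxy acid F5, which is used at once. Mitsunobu lactonisation (PPh3, DIAD, toluene, −20 °C) then closes the ring by carboxylate displacement at C7 with inversion, which comes back to the route at 8. The low temperature and non-polar solvent are chosen to suppress ionisation of the electron-rich benzylic centre.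

Further compounds
F1 | step 3 | racemic 2-[4-methoxy-3-(triisopropylsilyloxy)phenyl]-7-oxabicyclo[3.3.0]oct-1-en-3-one | O=C1CC2COCC2=C1c1ccc(OC)c(O[Si](C(C)C)(C(C)C)C(C)C)c1
F2 | step 9 | 2-{[(3R,4S)-4-{(S)-(tert-butyldimethylsilyloxy)[4-methoxy-3-(triisopropylsilyloxy)phenyl]methyl}tetrahydrofuran-3-yl]methyl}-4,4,5,5-tetramethyl-1,3,2-dioxaborolane | CC1(C)OB(C[C@H]2COC[C@H]2[C@H](O[Si](C)(C)C(C)(C)C)c3ccc(OC)c(O[Si](C(C)C)(C(C)C)C(C)C)c3)OC1(C)C
F3 | step 5 | (1R,2R,5R)-2-[4-methoxy-3-(triisopropylsilyloxy)phenyl]-7-oxabicyclo[3.3.0]octan-3-one (aryl exo) | O=C1C[C@H]2COC[C@H]2[C@@H]1c3ccc(OC)c(O[Si](C(C)C)(C(C)C)C(C)C)c3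
F4 | step 5 | (3aS,4R,7aR)-4-[4-methoxy-3-(triisopropylsilyloxy)phenyl]tetrahydro-1H-furo[3,4-c]pyran-6(4H)-one | O=C1C[C@H]2COC[C@H]2[C@@H](O1)c3ccc(OC)c(O[Si](C(C)C)(C(C)C)C(C)C)c3
F5 | step 5 | 2-[(3R,4S)-4-{(R)-hydroxy[4-methoxy-3-(triisopropylsilyloxy)phenyl]methyl}tetrahydrofuran-3-yl]acetic acid | OC(=O)C[C@H]1COC[C@H]1[C@@H](O)c3ccc(OC)c(O[Si](C(C)C)(C(C)C)C(C)C)c3
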